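Assumption: the target is taken as the achiral structure of the given SMILES, and 4-methoxy-6-methyl-2H-pyran-2-one (1) and 3,5-dimethoxyphenol (3) are taken as purchasable. Ring A is the 3,5-dihydroxyphenyl ring. Ring B is the central ring (C1 bears the oxygen to ring A, C2 and C4 bear OH, C6 bears the oxygen to ring C). Ring C is the 2,4,6-trihydroxyphenyl ring (ether at C1').

## The problem

Triphloroethol A (10) is a trimer of phloroglucinol in which three benzene rings are joined by two diaryl ether bonds; it has no stereocentre. The ethers are the first difficulty: the oxygen on C1 of ring B is flanked by two oxygen-bearing carbons, and the C6(B)–O–C1'(C) bridge joins a carbon with one ortho oxygen to a carbon with two, all on very electron-rich rings, which is the least favourable case for Ullmann or SNAr coupling. The second difficulty is regiochemical: seven hydroxyl groups of nearly equal reactivity are present, so which oxygen carries which ring has to follow from the construction and cannot be left to selective reactions on a polyphenol. The free polyphenol is oxidised by air in base and its rings are strong carbon nucleophiles, so the hydroxyl groups must stay masked until a last, non-oxidative step. The feature that opens a way is that C1 of ring B and C1' of ring C each lie between two oxygen-bearing ring carbons (C2/C6 and C2'/C6'). In the triketo form of such a ring this carbon is the one that was the terminal carbon (C6) of a 3,5-dioxohexanoyl chain before a Claisen closure joined it to the acyl carbon C1. Each hindered aryl–O–aryl bond can thus be made as a primary ArO–CH2 bond beside a masked ketone, and the six carbons of ring B, and then of ring C, closed around it by a Claisen condensation. These six carbons are C2 to C6 and the exocyclic CH2 of a 6-substituted 4-methoxy-2-pyrone.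

## Retrosynthesis

10 from 9. The four O–CH3 bonds are cut. Methyl is chosen over benzyl because the key step runs in methoxide, which can exchange the alkoxy group at C4 of a 2-pyrone (a vinylogous ester); with a methyl ether that exchange is degenerate. The forward step must cleave four unhindered aryl methyl ethers without touching the two diaryl ether bridges.

9 from 7. Ring C is cut at its C1'–C2' bond and C2' is reconnected to the oxygen on C6' as a lactone, so ring C becomes the 4-methoxy-2-pyrone of 7 (by way of the open-chain ester 8). The neighbouring cuts, C1'–O or O–C6(B), would require a coupling at a di-ortho-substituted carbon between two electron-rich rings. This cut turns the same ether into a primary alkyl aryl ether. Precursor 7 lacks a whole benzene ring and the hindered bridge. The forward reaction must open the lactone with methoxide and acylate the ArO–CH2 carbon with the resulting ester, in the presence of a free phenol on ring B.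

7 from 6 and 2. The O–CH2 bond is cut. Diol 6 is a symmetric resorcinol: its hydroxyl groups on C2 and C6 are equivalent, so it does not matter which one reacts. The third oxygen (C4) is already set apart as the methyl ether that came from the pyrone. Only mono- against bis-alkylation has to be controlled, which is done with an excess of recoverable 6. No protecting group is planned, because a free phenol should be tolerated in the next step.

6 from 4. The same cut as in ring C is made in ring B, at C1–C2. Pyrone atoms C2 to C6 of 4 become C2 to C6 of ring B and the exocyclic CH2 becomes C1. Precursor 4 has one benzene ring and no hindered ether. The forward reaction is the ring-opening and Claisen closure through ester 5.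

4 from 2 and 3. The O–CH2 bond is cut; the forward reaction is a Williamson etherification of phenol 3 with the primary bromide 2. The direction of the iteration is fixed by the structure: each ether oxygen sits on a carbonyl-derived carbon of the earlier ring and on the CH-derived carbon of the later ring, so ring A must exist first.

2 from 1. The C–Br bond is cut; side-chain bromination of pyrone 1. One building block, 2, is used twice and supplies all six carbons and the C4 oxygen of both ring B and ring C.

## Roads not taken

Alternative 1: the most obvious plan cuts both aryl–O bonds and joins three preformed phloroglucinol rings by copper-mediated Ullmann couplings. In a typical version 2-bromo-1,3,5-trimethoxybenzene A1 is coupled with 2-hydroxy-4,6-dimethoxybenzaldehyde A2 to give 2,4-dimethoxy-6-(2,4,6-trimethoxyphenoxy)benzaldehyde A3. The formyl group of A3 serves as a masked oxygen: Baeyer–Villiger oxidation and formate hydrolysis (a Dakin-type sequence) give 2,4-dimethoxy-6-(2,4,6-trimethoxyphenoxy)phenol A4. Phenol A4 is then arylated with a ring A aryl halide to the heptamethyl ether of the target, 2-[2-(3,5-dimethoxyphenoxy)-3,5-dimethoxyphenoxy]-1,3,5-trimethoxybenzene A5, which is demethylated. Both couplings join electron-rich partners at ortho-substituted positions; the second is at the hydroxyl group of A4, which is flanked by two oxygen substituents. Such couplings are slow at copper and prone to reductive loss of halide. The ring B oxygens need a separate differentiation device and an extra oxidation step. The chosen plan makes each bridge by SN2 at a primary carbon and lets the ring construction set the oxygen pattern.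

Alternative 2: a biomimetic cut of the same two C–O bonds, made forward by anodic dehydrogenative coupling of phenol 3 (a phenoxyl radical or phenoxonium ion captured by the oxygen of a second phenol). The first coupling would have to give the ortho-linked dimer 2-(3,5-dimethoxyphenoxy)-3,5-dimethoxyphenol A6, and a second one would have to join the free hydroxyl group of A6 to an ortho carbon of a third molecule of 3. Nothing in the substrate steers the coupling to oxygen rather than carbon (biaryl formation) or to an ortho rather than the para carbon, and nothing stops it at a trimer. A6 is also more easily oxidised than 3. The chosen plan fixes every connection by the order of two alkylations.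

Alternative 3: a convergent plan that forms ring B last with both ethers in place. Rhodium carbenoid O–H insertion of 3-diazo-6-methyl-2H-pyran-2,4(3H)-dione A7 into 3 with Rh2(OAc)4 as catalyst, sulfonylation of the 4-hydroxyl group so formed and addition–elimination of 2,4,6-trimethoxyphenol A8 at C4 would give 3-(3,5-dimethoxyphenoxy)-6-methyl-4-(2,4,6-trimethoxyphenoxy)-2H-pyran-2-one A9. Methoxide opening of A9 and Claisen closure from the C6 methyl group would then give ring B with its oxygens already differentiated. The plan was set aside for three reasons. The Claisen nucleophile derived from A9 would be the enolate of an unactivated methyl ketone, whereas the corresponding carbon of the chosen plan is also acidified by its aryloxy group. Ring C would sit as an aryloxide on the vinylogous ester carbon C4 and could be expelled by methoxide before the ring closes. The bond to ring C would still have to be made with the di-ortho-substituted phenol A8, and the diazo compound A7, the sulfonate and A8 each cost a step of their own. In the chosen plan no aryloxide is attached to an electrophilic carbon.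

Key step: step 3

## Steps

Step 1
Reactants: 1 4-methoxy-6-methyl-2H-pyran-2-one
Product: 2 6-(bromomethyl)-4-methoxy-2H-pyran-2-one
Conditions: NBS (1.05 equiv), (PhCO2)2 (cat.), PhCF3, reflux
Reagents that add atoms: N-bromosuccinimide, O=C1CCC(=O)N1Br
Why: Wohl–Ziegler bromination; the 6-methyl group is the allylic-type position of the pyrone and should be brominated under radical conditions in a non-polar solvent, which disfavour ionic bromination at C3. One equivalent of NBS limits double bromination.

Step 2
Reactants: 2 6-(bromomethyl)-4-methoxy-2H-pyran-2-one; 3 3,5-dimethoxyphenol
Product: 4 6-[(3,5-dimethoxyphenoxy)methyl]-4-methoxy-2H-pyran-2-one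
Conditions: K2CO3, acetone, 50 °C
Reagents that add atoms: none
Why: Williamson ether synthesis; the phenoxide of 3 displaces a primary, allylic-type bromide by SN2, and carbonate in a polar aprotic solvent should favour O- over C-alkylation. The bond that will become the hindered ring A–O–ring B bridge is made here without steric demand.

Step 3
Reactants: 4 6-[(3,5-dimethoxyphenoxy)methyl]-4-methoxy-2H-pyran-2-one
Product: 6 2-(3,5-dimethoxyphenoxy)-5-methoxybenzene-1,3-diol, via open-chain keto enoate 5 (not isolated)
Conditions: NaOMe (5 equiv), degassed MeOH, argon, 65 °C then 120 °C (sealed tube); aq. HCl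
Reagents that add atoms: none
Why: Proposed new method: methoxide should add to the lactone carbonyl (pyrone C2) of 4 and open the ring to ester 5, whose C2=C3 double bond keeps the geometry imposed by the ring (2E), so that the ester carbon and the keto-bearing chain stay cis. Reversible enolisation of the ketone towards the ArO–CH2 carbon (acidified by the carbonyl and by the aryloxy group) gives the enolate that attacks the ester carbon in a Dieckmann-type Claisen condensation, a favoured 6-(enolendo)-exo-trig closure that forms the C1–C2 bond of ring B. Loss of methoxide and enolisation then give the aromatic ring, which as its resorcinolate makes the sequence irreversible and draws the pyrone and ester equilibria through. The closest known reaction types are the base-mediated conversion of methyl 3,5-dioxohexanoate (from triacetic acid lactone) into phloroglucinol, the Claisen cyclisation of 3,5,7-triketo esters to acylphloroglucinols, and the same bond formation by the phloroglucinol-forming polyketide synthase. The selectivity needed is C- over O-acylation, and O-acylation only returns the pyrone, which methoxide reopens. The other enolisable position (between the ketone and the enol ether carbon) cannot reach an electrophile through a five- or six-membered ring and is only a resting state. Methoxide exchange at the vinylogous ester carbon is degenerate because that ether is methyl, and the same methyl ether marks the oxygen on C4 of ring B and leaves the two new hydroxyl groups equivalent. No stereocentre is formed.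

Step 4
Reactants: 6 2-(3,5-dimethoxyphenoxy)-5-methoxybenzene-1,3-diol (3 equiv); 2 6-(bromomethyl)-4-methoxy-2H-pyran-2-one (1 equiv)
Product: 7 6-{[2-(3,5-dimethoxyphenoxy)-3-hydroxy-5-methoxyphenoxy]methyl}-4-methoxy-2H-pyran-2-one
Conditions: K2CO3 (1.1 equiv on 2), DMF, argon, 0 °C to rt; excess 6 recovered by chromatography
Reagents that add atoms: none
Why: Williamson ether synthesis on a symmetric diol; the two hydroxyl groups of 6 are equivalent, so only mono- against bis-alkylation matters, and an excess of 6 with limiting base should keep the second alkylation low. The remaining hydroxyl is left free because a phenoxide is expected to be tolerated in step 5.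

Step 5
Reactants: 7 6-{[2-(3,5-dimethoxyphenoxy)-3-hydroxy-5-methoxyphenoxy]methyl}-4-methoxy-2H-pyran-2-one
Product: 9 2-[2-(3,5-dimethoxyphenoxy)-3-hydroxy-5-methoxyphenoxy]-5-methoxybenzene-1,3-diol, via open-chain keto enoate 8 (not isolated)
Conditions: NaOMe (6 equiv), degassed MeOH, argon, 65 °C then 120 °C (sealed tube); aq. HCl
Reagents that add atoms: none
Why: Proposed new method: the same methoxide ring-opening and 6-(enolendo)-exo-trig Claisen closure as in step 3, now building ring C around the ArO–CH2 carbon attached to ring B, with one more equivalent of base for the free phenol. The closest known reaction type is again the base-mediated cyclisation of methyl 3,5-dioxohexanoate to phloroglucinol. The tri-ortho-substituted ring B–O–ring C bridge is already in place as an ether before the ring closes.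

Step 6
Reactants: 9 2-[2-(3,5-dimethoxyphenoxy)-3-hydroxy-5-methoxyphenoxy]-5-methoxybenzene-1,3-diol
Product: 10 triphloroethol A, 2-[2-(3,5-dihydroxyphenoxy)-3,5-dihydroxyphenoxy]benzene-1,3,5-triol
Conditions: BBr3 (12 equiv), CH2Cl2, argon, −78 °C to rt; MeOH, then H2O
Reagents that add atoms: none
Why: Lewis acid cleavage of aryl methyl ethers; boron binds the ether oxygen and bromide attacks the methyl carbon by SN2. The diaryl ether oxygens are less basic and offer no sp3 carbon, so both bridges should survive; the excess of BBr3 covers the three free hydroxyl groups.

## Compound list

1 | 4-methoxy-6-methyl-2H-pyran-2-one | COC1=CC(=O)OC(C)=C1 | starting material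
2 | 6-(bromomethyl)-4-methoxy-2H-pyran-2-one | COC1=CC(=O)OC(CBr)=C1 | intermediate
3 | 3,5-dimethoxyphenol | COc1cc(O)cc(OC)c1 | starting material
4 | 6-[(3,5-dimethoxyphenoxy)methyl]-4-methoxy-2H-pyran-2-one | COC1=CC(=O)OC(COc2cc(OC)cc(OC)c2)=C1 | intermediate
5 | methyl (2E)-6-(3,5-dimethoxyphenoxy)-3-methoxy-5-oxohex-2-enoate (open-chain keto enoate, not isolated) | COC(=O)/C=C(/OC)CC(=O)COc1cc(OC)cc(OC)c1 | intermediate
6 | 2-(3,5-dimethoxyphenoxy)-5-methoxybenzene-1,3-diol | COc1cc(O)c(Oc2cc(OC)cc(OC)c2)c(O)c1 | intermediate
7 | 6-{[2-(3,5-dimethoxyphenoxy)-3-hydroxy-5-methoxyphenoxy]methyl}-4-methoxy-2H-pyran-2-one | COC1=CC(=O)OC(COc2cc(OC)cc(O)c2Oc2cc(OC)cc(OC)c2)=C1 | intermediate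
8 | methyl (2E)-6-[2-(3,5-dimethoxyphenoxy)-3-hydroxy-5-methoxyphenoxy]-3-methoxy-5-oxohex-2-enoate (open-chain keto enoate, not isolated) | COC(=O)/C=C(/OC)CC(=O)COc1cc(OC)cc(O)c1Oc1cc(OC)cc(OC)c1 | intermediate
9 | 2-[2-(3,5-dimethoxyphenoxy)-3-hydroxy-5-methoxyphenoxy]-5-methoxybenzene-1,3-diol | COc1cc(O)c(Oc2cc(OC)cc(O)c2Oc2cc(OC)cc(OC)c2)c(O)c1 | intermediate
10 | triphloroethol A, 2-[2-(3,5-dihydroxyphenoxy)-3,5-dihydroxyphenoxy]benzene-1,3,5-triol | Oc1cc(O)cc(Oc2c(O)cc(O)cc2Oc2c(O)cc(O)cc2O)c1 | target

## Step count and risks

Total step count: 6. Longest linear sequence: 6 steps (1 → 2 → 4 → 6 → 7 → 9 → 10); building block 2 enters twice.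

Step 3 (key step, proposed new method). The Claisen closure may be outrun. In the opened chain 5 the most acidic position is the CH2 between the ketone and the enol ether carbon. Its extended enolate is a resting state in which the ester is deactivated, so C-acylation from the aryloxy-bearing carbon may need temperatures at which methoxide cleaves the chain by a retro-Claisen reaction, or at which the material simply returns to the pyrone on work-up. The fallback uses known chemistry (Ullmann ether synthesis), sets out from 3 and comes back at 6. Commercial 5-methoxyresorcinol would be protected with MOMCl and iPr2NEt as 1-methoxy-3,5-bis(methoxymethoxy)benzene F1. This would be lithiated between the two MOM ethers, the stronger directing groups (n-BuLi, THF, 0 °C), and iodinated to 2-iodo-5-methoxy-1,3-bis(methoxymethoxy)benzene F2. Coupling of F2 with 3 (CuI, picolinic acid, K3PO4, DMSO, 90 °C) would give 2-(3,5-dimethoxyphenoxy)-5-methoxy-1,3-bis(methoxymethoxy)benzene F3, and HCl in MeOH would remove the MOM groups to give 6.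

Step 5 (proposed new method). The same competition as in step 3 applies. In addition the substrate carries a phenoxide on ring B that activates the ring carbon next to the OCH2 tether; attack of that carbon on the side-chain ketone (a five-membered ring closure followed by loss of water) would divert material. The phenoxide also makes the compound sensitive to traces of oxygen at the temperature required. The fallback uses known chemistry, sets out from 6 and comes back at 9. Copper-catalysed mono-arylation of an excess of 6 with the iodide F2 (CuI, picolinic acid, K3PO4, DMSO, 90 °C) would give 2-(3,5-dimethoxyphenoxy)-5-methoxy-3-[4-methoxy-2,6-bis(methoxymethoxy)phenoxy]phenol F4, and HCl in MeOH would release 9.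

Step 4. Over-alkylation to the bis-ether and C-alkylation of the phloroglucinol-type ring are the likely failures, because the first alkylation does not deactivate the second hydroxyl and the mono-phenoxide is an ambident nucleophile. The fallback separates the desymmetrisation from the use of bromide 2; it sets out from 6 and comes back at 7. Silylation with iPr3SiCl (1 equiv) and imidazole in DMF would give 2-(3,5-dimethoxyphenoxy)-5-methoxy-3-[(triisopropylsilyl)oxy]phenol F5, with unreacted 6 recovered. Alkylation of F5 with 2 (K2CO3, acetone), which can now occur only once, would give 6-({2-(3,5-dimethoxyphenoxy)-5-methoxy-3-[(triisopropylsilyl)oxy]phenoxy}methyl)-4-methoxy-2H-pyran-2-one F6. Bu4NF buffered with AcOH in THF would then give 7.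

Step 6. Incomplete cleavage of the four methyl ethers is possible, because partly demethylated material can leave solution as boron complexes. The air-sensitive heptaphenol may also be lost by oxidation during isolation. The fallback changes the isolation strategy; it sets out from 9 and comes back at 10. After the BBr3 treatment the crude product would be acetylated (Ac2O, pyridine) to triphloroethol A heptaacetate F7, which is stable and can be chromatographed free of incompletely demethylated material. Methanolysis with HCl in MeOH under argon would then release 10.

## Further compounds

F1 | step 3 | 1-methoxy-3,5-bis(methoxymethoxy)benzene | COCOc1cc(OC)cc(OCOC)c1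
F2 | step 3 | 2-iodo-5-methoxy-1,3-bis(methoxymethoxy)benzene | COCOc1cc(OC)cc(OCOC)c1I
F3 | step 3 | 2-(3,5-dimethoxyphenoxy)-5-methoxy-1,3-bis(methoxymethoxy)benzene | COCOc1cc(OC)cc(OCOC)c1Oc1cc(OC)cc(OC)c1
F4 | step 5 | 2-(3,5-dimethoxyphenoxy)-5-methoxy-3-[4-methoxy-2,6-bis(methoxymethoxy)phenoxy]phenol | COCOc1cc(OC)cc(OCOC)c1Oc1cc(OC)cc(O)c1Oc1cc(OC)cc(OC)c1
F5 | step 4 | 2-(3,5-dimethoxyphenoxy)-5-methoxy-3-[(triisopropylsilyl)oxy]phenol | COc1cc(O)c(Oc2cc(OC)cc(OC)c2)c(O[Si](C(C)C)(C(C)C)C(C)C)c1
F6 | step 4 | 6-({2-(3,5-dimethoxyphenoxy)-5-methoxy-3-[(triisopropylsilyl)oxy]phenoxy}methyl)-4-methoxy-2H-pyran-2-one | COC1=CC(=O)OC(COc2cc(OC)cc(O[Si](C(C)C)(C(C)C)C(C)C)c2Oc2cc(OC)cc(OC)c2)=C1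
F7 | step 6 | triphloroethol A heptaacetate, 2-[2-(3,5-diacetoxyphenoxy)-3,5-diacetoxyphenoxy]benzene-1,3,5-triyl triacetate | CC(=O)Oc1cc(OC(C)=O)cc(Oc2c(OC(C)=O)cc(OC(C)=O)cc2Oc2c(OC(C)=O)cc(OC(C)=O)cc2OC(C)=O)c1
A1 | alternative 1 | 2-bromo-1,3,5-trimethoxybenzene | COc1cc(OC)c(Br)c(OC)c1
A2 | alternative 1 | 2-hydroxy-4,6-dimethoxybenzaldehyde | COc1cc(O)c(C=O)c(OC)c1
A3 | alternative 1 | 2,4-dimethoxy-6-(2,4,6-trimethoxyphenoxy)benzaldehyde | COc1cc(OC)c(C=O)c(Oc2c(OC)cc(OC)cc2OC)c1
A4 | alternative 1 | 2,4-dimethoxy-6-(2,4,6-trimethoxyphenoxy)phenol | COc1cc(OC)c(O)c(Oc2c(OC)cc(OC)cc2OC)c1
A5 | alternative 1 | 2-[2-(3,5-dimethoxyphenoxy)-3,5-dimethoxyphenoxy]-1,3,5-trimethoxybenzene | COc1cc(OC)cc(Oc2c(OC)cc(OC)cc2Oc2c(OC)cc(OC)cc2OC)c1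
A6 | alternative 2 | 2-(3,5-dimethoxyphenoxy)-3,5-dimethoxyphenol | COc1cc(O)c(Oc2cc(OC)cc(OC)c2)c(OC)c1
A7 | alternative 3 | 3-diazo-6-methyl-2H-pyran-2,4(3H)-dione | CC1=CC(=O)C(=[N+]=[N-])C(=O)O1
A8 | alternative 3 | 2,4,6-trimethoxyphenol | COc1cc(OC)c(O)c(OC)c1
A9 | alternative 3 | 3-(3,5-dimethoxyphenoxy)-6-methyl-4-(2,4,6-trimethoxyphenoxy)-2H-pyran-2-one | CC1=CC(Oc2c(OC)cc(OC)cc2OC)=C(Oc2cc(OC)cc(OC)c2)C(=O)O1
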